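During the 40 h of dosing, the flask's free monomer arrives at a steady rate while its initiator stands in the flask from the start, charged in the smaller amount. The balance of initiator therefore carries the reckoning.

| flask | free monomer | initiator | remark | time |
|---|---|---|---|---|
| epsilon | 0.56 M (fed, over 40 h) | 3 mM | run made earlier; the fed solution adds 0.50 times the starting volume |  |
| theta | 0.88 M (fed, over 40 h) | 3 mM | run made earlier; the fed solution adds 0.50 times the starting volume |  |
| gamma | 0.40 M (fed, over 40 h) | 1.5 mM | run made earlier; the fed solution adds 0.50 times the starting volume |  |
| flask | 0.40 M (fed, over 40 h) | 3.0 mM | the fed solution adds 0.50 times the starting volume | 40 h |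

- epsilon (time / h: monomer in chains / %, free monomer / %): 10.0: 8, 19; 20.0: 14, 36; 30.0: 29, 45; 40.0: 46, 55; 50.0: 56, 37
- theta (time / h: monomer in chains / %, free monomer / %): 4.00: 0, 12; 12.0: 12, 21; 20.0: 15, 36; 30.0: 25, 45; 50.0: 55, 43
- gamma (time / h: monomer in chains / %, free monomer / %): 4.00: 1, 6; 12.0: 6, 25; 20.0: 10, 34; 30.0: 23, 52; 50.0: 44, 53

(standard deviation of a reading: 2 percentage points)

- charges are per starting volume, the dose included; the dosed solution carries all of it
- the average divides the monomer in chains by the number of chains, living and dead together; two radicals that join make one chain
- the earlier runs do not show the number of chains; that part of a forecast is a guess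
- percentages count the whole charge, also what has not yet gone in

1. average number of monomer units in a chain (living and dead chains, two that joined counted as one) at 40 h
2. part of the free monomer that has reacted at 40 h

In the first hours the dose outruns the reaction: the gamma run at 4.00 h holds 6 % as free monomer and 1 % in chains. At mid-dose the epsilon and theta runs read 14 % and 15 % in chains at 20.0 h, although the theta charge is larger. Percentages that ignore the charge point to a pseudo-first-order loss of free monomer, so the flask should follow these runs, which have its initiator charge. At 40.0 h the epsilon run reads 46 % in chains. After the dose, free monomer falls, to 37 % at 50.0 h in that run.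

The chain count is the open part. Supposing that each initiator lost gives two radicals and that two radicals join into one chain, one chain stands per initiator spent. The carried quantity is then the charge ratio, free monomer charged per initiator charged, 133. The average is this ratio times the part of free monomer reacted, divided by the part of initiator spent. The reckoning here takes the epsilon reading and guesses half of the initiator spent, which gives 123. The forecast stands higher, with 190 and 43 %, and says “Chain number is a guess”.

The flask gives 146 and 44.1 %, with 60 % of its initiator left. The forecast's conversion holds, and its average is too high by a factor of 1.30. The ratio, with these two parts, gives 146. The dosing of free monomer lowers the average: the same flask without the dose reaches 240 against 146, a factor of 1.65.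

    2 growing radical → dead chain (k = 9.70 × 10⁸ M⁻¹ s⁻¹)
    initiator → 2 initiating radical (k = 0.0129 h⁻¹)
    free monomer + growing radical → monomer in chains + growing radical, rate k3*[growing radical]*[free monomer] (k = 1.34 × 10⁷ M⁻¹ h⁻¹)
    free monomer + initiating radical → growing radical + monomer in chains (k = 33700 M⁻¹ s⁻¹)

A neighbouring flask, charged with 0.0075 M of initiator, has the ratio 53.3, and with 57.5 % reacted and 60 % of its initiator left this gives 76.1. The computed average for that neighbouring flask is 76.1.

The data were generated by integration on assumed constants; the scatter is artificial.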